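**Assumptions (remarks on the chemistry)**

- Atoms carry germacrane numbers in every structure, open-chain ones included: ring C1–C10, lactone carbons C11–C13, C14 on C10, C15 on C4.
- The antipodes of ProPhenol, BINOL and the oxazaborolidine are named from the accepted facial models of these catalysts; if an assay shows the opposite sense, the mirror-image ligand is used and nothing else changes.
- Pent-1-en-4-yne (1), the silyl propargyl ether 6, (tributylstannyl)methanol (12) and but-3-en-2-one (14) are taken as purchased.

## The problem

The target 26 is a germacra-1(10),4,7(11)-trien-12,6-olide: a ten-membered carbocycle with two E trisubstituted alkenes, fused through C6 and C7 to a tetrasubstituted butenolide whose α-carbon C11 carries the C13 acetoxymethyl group. The three stereocentres, C2 (R, acetate), C6 (R, lactone oxygen) and C8 (S, methacrylate), are all allylic and lie in 1,5-relationships, so none can be trusted to direct another across an open chain. The central difficulty is the medium ring, whose closure must also respect the geometry of whichever alkene is formed in it. The C6–H is both allylic and the γ-hydrogen of the butenolide, so base of any strength epimerises it. The 1,5-diene cyclises transannularly under acid and undergoes Cope rearrangement on heating. The C13 acetate is an allylic leaving group on an electron-poor alkene and the methacrylate polymerises, so both belong at the end. The enabling feature is that C2(O)–C1=C10(CH3)–C9 is exactly the unit produced by 1,4-opening of an isopropenyl epoxide. C8 sits on the butenolide β-carbon C7, so a nitro group there gives a vinylogous α-nitro ester, far more acidic than C6–H, and the nitro group can afterwards be exchanged for oxygen.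

## Retrosynthesis

**26 to 24.** The C8–O acyl bond is cut first, giving alcohol 25, which is traced to ketone 24. C8 is remote from C2 and C6 and the ring conformation is not known in advance, so a reagent-controlled reduction is preferred to any relay from the ring. The polymerisable ester then appears only in the last step.

**24 to 20.** Both acetates are removed to diol 23, the C13 oxygen is re-silylated to 22, and the C8 carbonyl is traced to the nitro group of 20. The order matters. A nitronate next to a C13 acetate would expel it, and acylating the alcohol in the presence of the acidic nitro group would O-acylate the nitronate. The forward sequence therefore converts nitro to ketone first, and only then desilylates and acetylates C2 and C13 together.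

**20 to 19 (key cut, C8–C9).** This cut removes the ring and leaves an acyclic vinyl epoxide 19 with the nitromethyl butenolide as the only acidic site. The neighbouring cuts C7–C8 or C9–C10 would need strong base or an organometallic that the butenolide cannot tolerate. The forward reaction must close at C9 and give the E C1=C10 bond.

**19 to 17.** The C8–N bond is cut to allylic bromide 18, and the C9 methylene is removed to give epoxy ketone 17. The nitro group is placed last because its acidity is incompatible with an enone, with a lanthanum alkoxide catalyst and with a titanium methylidene. The methylenation must be non-basic because the butenolide is already present.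

**17 to 15.** The bromide goes back to the primary alcohol 16 and the C1–C2 epoxide to the E enone 15. Catalytic nucleophilic epoxidation sets C1 and C2 independently of the distant C6 centre, and the C2–O bond formed here is kept to the end.

**15 to 13 + 14.** The C1=C2 bond is cut by cross-metathesis into terminal alkene 13 and enone 14. This avoids a protected C2 alcohol, its unmasking and a β,γ-unsaturated aldehyde, which an olefination route would need.

**13 to 11 + 12.** The C7–C8 bond is cut to vinyl iodide 11 and stannane 12. A neutral sp2–sp3 coupling is chosen over base-mediated substitution so that C6 is not put at risk.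

**11 to 8.** The lactone C6–O bond and the C7–I bond are cut by iodolactonisation to allenoic acid 10, and C11–C12 by carbonylation to trifluoroacetate 9 and alcohol 8. This places the carboxyl, the iodide and C13 on the alkene in one sequence, with C6 derived from the carbinol centre of 8 by a stereospecific anti/anti pathway.

**8 to 5 + 6.** The C6–C7 bond is cut to enal 5 and alkyne 6. A catalytic asymmetric alkynylation sets the only stereocentre of this stage.

**5 to 1.** Enal 5 comes from allylic alcohol 4, and 4 from enyne 1 by cutting C4–C15 and C5–C6. Syn carbometallation fixes the E C4=C5 geometry once and for all.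

## Roads not taken

**Alternative 1:** hetero-Pauson–Khand closure of both rings.
- Cut: C6–C7, C11–C12 and C12–O together.
- Forward step: Mo(CO)3(DMF)3 would join the alkyne, the enal carbonyl and CO of the open-chain ynal A1 to give the bicyclic lactone A2.
- Merits: the butenolide and the carbocycle arise in one step, the C2 and C13 acetates are already in place, and C8 is set in the chain. The route would be markedly shorter than the chosen one and needs no oxidation-state detour at C8; in step economy it is clearly better.
- Weak points: aldehyde–alkyne cyclocarbonylations are established where the tether closes a five- or six-membered ring, not a ten-membered one held open by two E alkenes. The enal carbonyl is a poor partner. The alkyne and the C1=C10 alkene form a 1,6-enyne, the ideal substrate for the ordinary all-carbon Pauson–Khand reaction. Zerovalent molybdenum can also ionise the propargylic C13 acetate. C6 would be controlled only by the distant C8 centre.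
- Comparison: the chosen plan is longer and spends three steps adjusting C8. Against that it sets a ring closure of a documented type and a C6 centre fixed by a catalyst before the ring exists.

**Alternative 2:** anionic oxy-Cope ring expansion.
- Cut: C2–C3, with C5–C10 re-joined in the precursor, the furan-fused trans-dialkenylcyclohexanol A3.
- Forward step: KH with 18-crown-6 forms the C5 alkoxide, the [3,3] shift expands ring B, and PhNTf2 traps the enolate as triflate A4.
- Merits: this is the most dependable entry to E,E-cyclodeca-1,5-dienes. The chair transition state fixes both alkene geometries and relays the enol ether geometry to C2. In ring formation and alkene geometry it is better than the chosen plan.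
- Weak points: A3 carries a quaternary C10 next to a tertiary carbinol C5 with trans alkenyl groups, plus C8, and is long to make. After the expansion the triflate must be reduced and the furan oxidised regioselectively to the C12 lactone. C6 is then created last, by reduction in a strained, acid-sensitive ring with no element to control it.
- Comparison: the chosen plan sets against the oxy-Cope a C6 centre fixed from the start and a butenolide never generated from a furan. Its price is the uncertain π-allyl geometry.

**Alternative 3:** Stille furanophane closure.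
- Cut: C5–C6 of a furan analogue.
- Forward step: Pd2(dba)3 with AsPh3 would couple the furylstannane and the E vinyl iodide of A5 to give furanophane A6.
- Merits: sp2–sp2 coupling under neutral conditions is among the most reliable macrocyclisations. Both alkenes are made beforehand with defined geometry and the C2, C8 and C13 oxygens are close to their final form. In geometric security it is better than the chosen plan.
- Weak points: A6 is a 2,3-bridged furan in a ten-membered ring with two E alkenes, which is strained. A5 needs two separate asymmetric steps and an acyclic E trisubstituted alkene. The route ends with the same dearomatisation as alternative 2: oxidation of the furan beside two electron-rich alkenes, then an uncontrolled reduction at C6.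
- Comparison: the chosen plan answers with early, catalyst-controlled C6 and an intact butenolide throughout, and accepts the risk of the ring closure itself.

Key step: step 13

## Route

Step 1
Reactants: 1 pent-1-en-4-yne
Product: 4 (2E)-3-methylhexa-2,5-dien-1-ol, via alkenyl(dimethyl)alane 2 (not isolated), via lithium alkenylaluminate 3 (not isolated)
Conditions: Me3Al, Cp2ZrCl2 (0.25 equiv), CH2Cl2, 0 °C to rt; n-BuLi, THF, −78 °C; (CH2O)n, rt; H2O
Reagents that add atoms: trimethylaluminium, C[Al](C)C; formaldehyde (as paraformaldehyde), C=O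
Why: Negishi zirconium-catalysed methylalumination adds CH3 and Al syn across the terminal alkyne (methyl to the internal carbon) and leaves the monosubstituted alkene alone; the aluminate is hydroxymethylated with retention, which fixes the E C4=C5 geometry.

Step 2
Reactants: 4 (2E)-3-methylhexa-2,5-dien-1-ol
Product: 5 (2E)-3-methylhexa-2,5-dienal
Conditions: MnO2, CH2Cl2, rt
Reagents that add atoms: none
Why: Allylic oxidation with MnO2 is neutral, so the skipped diene and the E geometry survive; the volatile aldehyde is carried on as a solution.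

Step 3
Reactants: 5 (2E)-3-methylhexa-2,5-dienal; 6 tert-butyldimethyl(prop-2-yn-1-yloxy)silane
Product: 8 (4S,5E)-1-[(tert-butyldimethylsilyl)oxy]-6-methylnona-5,8-dien-2-yn-4-ol, via alkynyl(methyl)zinc 7 (not isolated)
Conditions: Me2Zn, (R,R)-ProPhenol (10 mol %), Ph3P=O (20 mol %), toluene, 0 °C
Reagents that add atoms: none
Why: Zinc–ProPhenol catalysed asymmetric alkynylation of an enal (Trost); the dinuclear zinc alkoxide delivers the alkynyl group to one aldehyde face and sets the carbinol C6 as S, the configuration that steps 5 and 6 invert to 6R.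

Step 4
Reactants: 8 (4S,5E)-1-[(tert-butyldimethylsilyl)oxy]-6-methylnona-5,8-dien-2-yn-4-ol
Product: 9 (4S,5E)-1-[(tert-butyldimethylsilyl)oxy]-6-methylnona-5,8-dien-2-yn-4-yl trifluoroacetate
Conditions: (CF3CO)2O, pyridine, CH2Cl2, −20 °C; used crude
Reagents that add atoms: trifluoroacetic anhydride, O=C(OC(=O)C(F)(F)F)C(F)(F)F
Why: O-acylation leaves C6 untouched; the trifluoroacetate is reactive enough for zerovalent palladium at or below room temperature yet less prone to ionise than a sulfonate on this allylic, propargylic carbon.

Step 5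
Reactants: 9 (4S,5E)-1-[(tert-butyldimethylsilyl)oxy]-6-methylnona-5,8-dien-2-yn-4-yl trifluoroacetate
Product: 10 (Ra,5E)-2-{[(tert-butyldimethylsilyl)oxy]methyl}-6-methylnona-2,3,5,8-tetraenoic acid
Conditions: Pd(PPh3)4 (5 mol %), CO (1 atm), 2,6-lutidine, THF/H2O, 0 °C to rt
Reagents that add atoms: carbon monoxide, [C-]#[O+]; water, O
Why: Palladium-catalysed carbonylation of a propargylic ester (Tsuji, Marshall): anti SN2′ oxidative addition gives the allenylpalladium, CO insertion with retention and hydrolysis give the 2,3-allenoic acid, so the S centre becomes the Ra axis. Low temperature and CO saturation keep carbonylation ahead of allenylpalladium equilibration and of the [1,5]-hydrogen shift of the vinylallene; the acid is used at once.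

Step 6
Reactants: 10 (Ra,5E)-2-{[(tert-butyldimethylsilyl)oxy]methyl}-6-methylnona-2,3,5,8-tetraenoic acid
Product: 11 (5R)-3-{[(tert-butyldimethylsilyl)oxy]methyl}-4-iodo-5-[(1E)-2-methylpenta-1,4-dien-1-yl]furan-2(5H)-one
Conditions: I2, NaHCO3, MeCN, −20 to 0 °C, dark
Reagents that add atoms: iodine, II
Why: Iodolactonisation of a 2,3-allenoic acid as its carboxylate (Ma): iodine activates the C6=C7 bond and the carboxylate closes the five-membered ring at C6 anti to iodine, so the axis is transferred to a 6R centre (overall inversion relative to 8) and C7 receives the iodide needed next.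

Step 7
Reactants: 11 (5R)-3-{[(tert-butyldimethylsilyl)oxy]methyl}-4-iodo-5-[(1E)-2-methylpenta-1,4-dien-1-yl]furan-2(5H)-one; 12 (tributylstannyl)methanol
Product: 13 (5R)-3-{[(tert-butyldimethylsilyl)oxy]methyl}-4-(hydroxymethyl)-5-[(1E)-2-methylpenta-1,4-dien-1-yl]furan-2(5H)-one
Conditions: Pd2(dba)3 (5 mol %), AsPh3 (20 mol %), CuI (10 mol %), DMF, 45 °C
Reagents that add atoms: none
Why: Stille coupling of a β-iodo enoate with a hydroxymethylstannane forms C7–C8 without base, so the labile C6–H is not touched; the new hydroxymethyl group is trans to the lactone carbonyl across C7=C11 and cannot translactonise.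

Step 8
Reactants: 13 (5R)-3-{[(tert-butyldimethylsilyl)oxy]methyl}-4-(hydroxymethyl)-5-[(1E)-2-methylpenta-1,4-dien-1-yl]furan-2(5H)-one; 14 but-3-en-2-one
Product: 15 (5R)-3-{[(tert-butyldimethylsilyl)oxy]methyl}-4-(hydroxymethyl)-5-[(1E,4E)-2-methyl-6-oxohepta-1,4-dien-1-yl]furan-2(5H)-one
Conditions: 14 (5 equiv), second-generation Hoveyda–Grubbs catalyst RuCl2(H2IMes)(=CH-C6H4-2-OiPr) (5 mol %), CH2Cl2, 40 °C
Reagents that add atoms: none
Why: Cross-metathesis of a monosubstituted alkene with an electron-poor vinyl ketone gives the E enone; the trisubstituted C4=C5 bond and the tetrasubstituted butenolide alkene do not react with the ruthenium carbene.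

Step 9
Reactants: 15 (5R)-3-{[(tert-butyldimethylsilyl)oxy]methyl}-4-(hydroxymethyl)-5-[(1E,4E)-2-methyl-6-oxohepta-1,4-dien-1-yl]furan-2(5H)-one
Product: 16 (5R)-5-{(1E)-3-[(2R,3S)-3-acetyloxiran-2-yl]-2-methylprop-1-en-1-yl}-3-{[(tert-butyldimethylsilyl)oxy]methyl}-4-(hydroxymethyl)furan-2(5H)-one
Conditions: La(OiPr)3 (10 mol %), (R)-BINOL (10 mol %), Ph3As=O (10 mol %), t-BuOOH, 4 Å MS, THF, rt
Reagents that add atoms: tert-butyl hydroperoxide, CC(C)(C)OO
Why: Shibasaki lanthanum–BINOL nucleophilic epoxidation of an E enone: catalyst-bound tert-butyl peroxide adds to C2 and closes the trans epoxide, and the (R)-BINOL complex is expected to give the αS,βR epoxy ketone, i.e. the C2–O bond with the R configuration kept to the target. The electron-rich C4=C5 bond and the tetrasubstituted butenolide are not attacked by a nucleophilic oxidant; any C6 epimer carried from steps 5 and 6 is now a diastereomer and can be removed.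

Step 10
Reactants: 16 (5R)-5-{(1E)-3-[(2R,3S)-3-acetyloxiran-2-yl]-2-methylprop-1-en-1-yl}-3-{[(tert-butyldimethylsilyl)oxy]methyl}-4-(hydroxymethyl)furan-2(5H)-one
Product: 17 (5R)-5-{(1E)-3-[(2R,3S)-3-acetyloxiran-2-yl]-2-methylprop-1-en-1-yl}-4-(bromomethyl)-3-{[(tert-butyldimethylsilyl)oxy]methyl}furan-2(5H)-one
Conditions: CBr4, PPh3, 2,6-lutidine, CH2Cl2, 0 °C
Reagents that add atoms: carbon tetrabromide, BrC(Br)(Br)Br
Why: Appel bromination is an SN2 displacement at the primary allylic carbon under near-neutral conditions; an SN2′ path is closed because the alkene is tetrasubstituted, and the epoxy ketone is inert to the phosphonium reagent at 0 °C.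

Step 11
Reactants: 17 (5R)-5-{(1E)-3-[(2R,3S)-3-acetyloxiran-2-yl]-2-methylprop-1-en-1-yl}-4-(bromomethyl)-3-{[(tert-butyldimethylsilyl)oxy]methyl}furan-2(5H)-one
Product: 18 (5R)-4-(bromomethyl)-3-{[(tert-butyldimethylsilyl)oxy]methyl}-5-{(1E)-2-methyl-3-[(2R,3R)-3-(prop-1-en-2-yl)oxiran-2-yl]prop-1-en-1-yl}furan-2(5H)-one
Conditions: Cp2Ti(μ-Cl)(μ-CH2)AlMe2 (Tebbe reagent, 1.2 equiv), pyridine (cat.), THF/toluene, −40 to 0 °C
Reagents that add atoms: Tebbe reagent Cp2Ti(μ-Cl)(μ-CH2)AlMe2, C[Al-]1(C)C[Ti]([Cl+]1)(C1C=CC=C1)C1C=CC=C1
Why: Tebbe methylenation: the Lewis base releases the titanium methylidene Cp2Ti=CH2 from its chloride-bridged aluminium adduct, and this converts the ketone into the 1,1-disubstituted alkene through an oxatitanacyclobutane without any basic species, so neither the C6–H nor the epoxide stereocentres are disturbed. Ketones react far faster than lactones with the titanium methylidene, and only the CH2 group of the reagent enters the product.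

Step 12
Reactants: 18 (5R)-4-(bromomethyl)-3-{[(tert-butyldimethylsilyl)oxy]methyl}-5-{(1E)-2-methyl-3-[(2R,3R)-3-(prop-1-en-2-yl)oxiran-2-yl]prop-1-en-1-yl}furan-2(5H)-one
Product: 19 (5R)-3-{[(tert-butyldimethylsilyl)oxy]methyl}-5-{(1E)-2-methyl-3-[(2R,3R)-3-(prop-1-en-2-yl)oxiran-2-yl]prop-1-en-1-yl}-4-(nitromethyl)furan-2(5H)-one
Conditions: NaNO2, phloroglucinol, DMF, 0 °C to rt; work-up at pH 4–5
Reagents that add atoms: sodium nitrite, [Na+].[O-]N=O
Why: Kornblum nitrite displacement at an activated primary bromide (a vinylogous α-bromo ester) gives the nitro compound by N-attack; phloroglucinol traps the nitrite ester by-product that would nitrosate the acidic product, and nitrite is too weak a nucleophile to open the epoxide.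

Step 13
Reactants: 19 (5R)-3-{[(tert-butyldimethylsilyl)oxy]methyl}-5-{(1E)-2-methyl-3-[(2R,3R)-3-(prop-1-en-2-yl)oxiran-2-yl]prop-1-en-1-yl}-4-(nitromethyl)furan-2(5H)-one
Product: 20 (1(10)E,2R,4E,6R,8RS)-13-[(tert-butyldimethylsilyl)oxy]-2-hydroxy-8-nitrogermacra-1(10),4,7(11)-trien-12,6-olide
Conditions: Pd2(dba)3·CHCl3 (5 mol %), P(OiPr)3 (30 mol %), THF, 0.002 M by slow addition, rt to 40 °C
Reagents that add atoms: none
Why: Zerovalent palladium coordinates the isopropenyl group anti to the epoxide oxygen and ionises C1–O with inversion, which releases the ring strain and gives a zwitterionic π-allylpalladium complex over C1–C10–C9 with a C2 alkoxide; this alkoxide is the only base present and deprotonates the C8 nitromethyl group, a vinylogous α-nitro ester and by far the strongest carbon acid in the molecule. The soft nitronate attacks the unsubstituted allyl terminus C9 anti to palladium, forms C8–C9 and frees the catalyst; the closest known chemistry is the Trost macrocyclisation of vinyl epoxides carrying a tethered pronucleophile under neutral conditions, together with the Tsuji–Trost C-allylation of nitronates. The ten-membered ring closes end to end, with all three allyl carbons becoming ring members. The one new stereocentre, C8, is not controlled (both epimers are carried on and the centre is erased in step 14), while C2 keeps the configuration from step 9 because its C–O bond is never broken, and C6 meets no external base. Attack at C9 and not C1 follows the usual distal preference of vinyl epoxides and is reinforced because closure at C1 would put the E C4=C5 bond into an eight-membered ring. C-alkylation at C8 rather than C11 is favoured because C11 is fully substituted and O-allylation of nitronates is reversible under palladium. The E C1=C10 bond requires closure through the syn π-allyl isomer (C2 cis to the C10 methyl), the thermodynamically preferred isomer, reached by π–σ–π exchange that should be fast against a slow closure at high dilution; the C10 methyl narrows that preference and this is the main hazard.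

Step 14
Reactants: 20 (1(10)E,2R,4E,6R,8RS)-13-[(tert-butyldimethylsilyl)oxy]-2-hydroxy-8-nitrogermacra-1(10),4,7(11)-trien-12,6-olide
Product: 22 (1(10)E,2R,4E,6R)-13-[(tert-butyldimethylsilyl)oxy]-2-hydroxy-8-oxogermacra-1(10),4,7(11)-trien-12,6-olide, via C8 ketimine 21 (not isolated)
Conditions: TiCl3 (aq., 4–5 equiv), NH4OAc, THF/MeOH/H2O, pH 5–6, 0 °C to rt
Reagents that add atoms: water, O
Why: McMurry reductive Nef reaction: at pH 5–6 the acidic nitro compound is in equilibrium with its nitronate, trivalent titanium reduces it to the ketimine, and water hydrolyses this to the ketone, which erases the C8 centre. The buffered medium spares the acid-sensitive diene, the lactone and the silyl ether, and the nitronate never meets a C13 acetate.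

Step 15
Reactants: 22 (1(10)E,2R,4E,6R)-13-[(tert-butyldimethylsilyl)oxy]-2-hydroxy-8-oxogermacra-1(10),4,7(11)-trien-12,6-olide
Product: 23 (1(10)E,2R,4E,6R)-2,13-dihydroxy-8-oxogermacra-1(10),4,7(11)-trien-12,6-olide
Conditions: HF·pyridine, pyridine, THF, 0 °C
Reagents that add atoms: none
Why: Buffered fluoride cleaves the primary silyl ether without the acid that would trigger transannular cyclisation of the diene and without the base that would enolise C6.

Step 16
Reactants: 23 (1(10)E,2R,4E,6R)-2,13-dihydroxy-8-oxogermacra-1(10),4,7(11)-trien-12,6-olide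
Product: 24 (1(10)E,2R,4E,6R)-2,13-diacetoxy-8-oxogermacra-1(10),4,7(11)-trien-12,6-olide
Conditions: Ac2O, pyridine, DMAP (cat.), CH2Cl2, 0 °C
Reagents that add atoms: acetic anhydride, CC(=O)OC(C)=O
Why: One standard acylation installs the C2 and C13 acetates together; pyridine is too weak a base to remove the C6–H, and C2 is acylated with retention.

Step 17
Reactants: 24 (1(10)E,2R,4E,6R)-2,13-diacetoxy-8-oxogermacra-1(10),4,7(11)-trien-12,6-olide
Product: 25 (1(10)E,2R,4E,6R,8S)-2,13-diacetoxy-8-hydroxygermacra-1(10),4,7(11)-trien-12,6-olide
Conditions: (R)-2-methyl-CBS-oxazaborolidine (0.5 equiv), catecholborane, toluene/CH2Cl2, −78 °C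
Reagents that add atoms: none
Why: Corey–Bakshi–Shibata reduction: the ketone binds the oxazaborolidine with the bulky C7 alkenyl side away from the catalyst and hydride is delivered to the face that gives 8S, by analogy with aryl and alkenyl ketones. Catecholborane at −78 °C reduces neither the esters nor the lactone and does not hydroborate the trisubstituted alkenes.

Step 18
Reactants: 25 (1(10)E,2R,4E,6R,8S)-2,13-diacetoxy-8-hydroxygermacra-1(10),4,7(11)-trien-12,6-olide
Product: 26 (1(10)E,2R,4E,6R,8S)-2,13-diacetoxy-8-(2-methylprop-2-enoyloxy)germacra-1(10),4,7(11)-trien-12,6-olide (CNP0309304.1)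
Conditions: methacrylic anhydride, Et3N, DMAP (cat.), CH2Cl2, 0 °C
Reagents that add atoms: methacrylic anhydride, C=C(C)C(=O)OC(=O)C(C)=C
Why: DMAP-catalysed acylation of the secondary alcohol with retention at C8; the polymerisable ester is introduced last and at low temperature, well below the range of the Cope rearrangement.

## Compound list

1 | pent-1-en-4-yne | C#CCC=C | starting material
2 | dimethyl[(1E)-2-methylpenta-1,4-dien-1-yl]alane | C=CC/C(C)=C/[Al](C)C | intermediate
3 | lithium butyl(dimethyl)[(1E)-2-methylpenta-1,4-dien-1-yl]aluminate | [Li+].C=CC/C(C)=C/[Al-](C)(C)CCCC | intermediate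
4 | (2E)-3-methylhexa-2,5-dien-1-ol | C=CC/C(C)=C/CO | intermediate
5 | (2E)-3-methylhexa-2,5-dienal | C=CC/C(C)=C/C=O | intermediate
6 | tert-butyldimethyl(prop-2-yn-1-yloxy)silane | C#CCO[Si](C)(C)C(C)(C)C | starting material
7 | methyl{3-[(tert-butyldimethylsilyl)oxy]prop-1-yn-1-yl}zinc | C[Zn]C#CCO[Si](C)(C)C(C)(C)C | intermediate
8 | (4S,5E)-1-[(tert-butyldimethylsilyl)oxy]-6-methylnona-5,8-dien-2-yn-4-ol | C=CC/C(C)=C/[C@H](O)C#CCO[Si](C)(C)C(C)(C)C | intermediate
9 | (4S,5E)-1-[(tert-butyldimethylsilyl)oxy]-6-methylnona-5,8-dien-2-yn-4-yl trifluoroacetate | C=CC/C(C)=C/[C@H](OC(=O)C(F)(F)F)C#CCO[Si](C)(C)C(C)(C)C | intermediate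
10 | (Ra,5E)-2-{[(tert-butyldimethylsilyl)oxy]methyl}-6-methylnona-2,3,5,8-tetraenoic acid | OC(=O)C(CO[Si](C)(C)C(C)(C)C)=[C@]=C([H])/C=C(C)/CC=C | intermediate
11 | (5R)-3-{[(tert-butyldimethylsilyl)oxy]methyl}-4-iodo-5-[(1E)-2-methylpenta-1,4-dien-1-yl]furan-2(5H)-one | C=CC/C(C)=C/[C@H]1OC(=O)C(CO[Si](C)(C)C(C)(C)C)=C1I | intermediate
12 | (tributylstannyl)methanol | CCCC[Sn](CCCC)(CCCC)CO | starting material
13 | (5R)-3-{[(tert-butyldimethylsilyl)oxy]methyl}-4-(hydroxymethyl)-5-[(1E)-2-methylpenta-1,4-dien-1-yl]furan-2(5H)-one | C=CC/C(C)=C/[C@H]1OC(=O)C(CO[Si](C)(C)C(C)(C)C)=C1CO | intermediate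
14 | but-3-en-2-one | C=CC(C)=O | starting material
15 | (5R)-3-{[(tert-butyldimethylsilyl)oxy]methyl}-4-(hydroxymethyl)-5-[(1E,4E)-2-methyl-6-oxohepta-1,4-dien-1-yl]furan-2(5H)-one | CC(=O)/C=C/C/C(C)=C/[C@H]1OC(=O)C(CO[Si](C)(C)C(C)(C)C)=C1CO | intermediate
16 | (5R)-5-{(1E)-3-[(2R,3S)-3-acetyloxiran-2-yl]-2-methylprop-1-en-1-yl}-3-{[(tert-butyldimethylsilyl)oxy]methyl}-4-(hydroxymethyl)furan-2(5H)-one | CC(=O)[C@H]1O[C@@H]1C/C(C)=C/[C@H]1OC(=O)C(CO[Si](C)(C)C(C)(C)C)=C1CO | intermediate
17 | (5R)-5-{(1E)-3-[(2R,3S)-3-acetyloxiran-2-yl]-2-methylprop-1-en-1-yl}-4-(bromomethyl)-3-{[(tert-butyldimethylsilyl)oxy]methyl}furan-2(5H)-one | CC(=O)[C@H]1O[C@@H]1C/C(C)=C/[C@H]1OC(=O)C(CO[Si](C)(C)C(C)(C)C)=C1CBr | intermediate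
18 | (5R)-4-(bromomethyl)-3-{[(tert-butyldimethylsilyl)oxy]methyl}-5-{(1E)-2-methyl-3-[(2R,3R)-3-(prop-1-en-2-yl)oxiran-2-yl]prop-1-en-1-yl}furan-2(5H)-one | C=C(C)[C@H]1O[C@@H]1C/C(C)=C/[C@H]1OC(=O)C(CO[Si](C)(C)C(C)(C)C)=C1CBr | intermediate
19 | (5R)-3-{[(tert-butyldimethylsilyl)oxy]methyl}-5-{(1E)-2-methyl-3-[(2R,3R)-3-(prop-1-en-2-yl)oxiran-2-yl]prop-1-en-1-yl}-4-(nitromethyl)furan-2(5H)-one | C=C(C)[C@H]1O[C@@H]1C/C(C)=C/[C@H]1OC(=O)C(CO[Si](C)(C)C(C)(C)C)=C1C[N+](=O)[O-] | intermediate
20 | (1(10)E,2R,4E,6R,8RS)-13-[(tert-butyldimethylsilyl)oxy]-2-hydroxy-8-nitrogermacra-1(10),4,7(11)-trien-12,6-olide | O=[N+]([O-])C1C/C(C)=C/[C@H](O)C/C(C)=C/[C@H]2OC(=O)C(CO[Si](C)(C)C(C)(C)C)=C12 | intermediate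
21 | (1(10)E,2R,4E,6R)-13-[(tert-butyldimethylsilyl)oxy]-2-hydroxy-8-iminogermacra-1(10),4,7(11)-trien-12,6-olide | N=C1C/C(C)=C/[C@H](O)C/C(C)=C/[C@H]2OC(=O)C(CO[Si](C)(C)C(C)(C)C)=C12 | intermediate
22 | (1(10)E,2R,4E,6R)-13-[(tert-butyldimethylsilyl)oxy]-2-hydroxy-8-oxogermacra-1(10),4,7(11)-trien-12,6-olide | O=C1C/C(C)=C/[C@H](O)C/C(C)=C/[C@H]2OC(=O)C(CO[Si](C)(C)C(C)(C)C)=C12 | intermediate
23 | (1(10)E,2R,4E,6R)-2,13-dihydroxy-8-oxogermacra-1(10),4,7(11)-trien-12,6-olide | O=C1C/C(C)=C/[C@H](O)C/C(C)=C/[C@H]2OC(=O)C(CO)=C12 | intermediate
24 | (1(10)E,2R,4E,6R)-2,13-diacetoxy-8-oxogermacra-1(10),4,7(11)-trien-12,6-olide | O=C1C/C(C)=C/[C@H](OC(C)=O)C/C(C)=C/[C@H]2OC(=O)C(COC(C)=O)=C12 | intermediate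
25 | (1(10)E,2R,4E,6R,8S)-2,13-diacetoxy-8-hydroxygermacra-1(10),4,7(11)-trien-12,6-olide | O[C@H]1C/C(C)=C/[C@H](OC(C)=O)C/C(C)=C/[C@H]2OC(=O)C(COC(C)=O)=C12 | intermediate
26 | (1(10)E,2R,4E,6R,8S)-2,13-diacetoxy-8-(2-methylprop-2-enoyloxy)germacra-1(10),4,7(11)-trien-12,6-olide (CNP0309304.1) | C=C(C)C(=O)O[C@H]1C/C(C)=C/[C@H](OC(C)=O)C/C(C)=C/[C@H]2OC(=O)C(COC(C)=O)=C12 | target

## Step count and least certain steps

Total step count: 18. Longest linear sequence: 18 steps (1 to 26); the partners 6, 12 and 14 are purchased.

**Step 13 (key step).**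
- What may go wrong: leakage of alkene geometry. The anti π-allyl isomer has the less strained cis arrangement of C2 and C9 in the forming ring, and the C10 methyl weakens the syn preference, so closure may run through it to the 1(10)Z ring. If closure is slow, the π-allyl alkoxide can also oligomerise or shift hydride to an enone. Dilution and slow addition are the first answer to the latter.
- Fallback (sets out from 19, returns at 20): the closure is run as before and the 1(10)Z ring isomer F1 is taken on. MnO2 oxidises its allylic C2 carbinol to the Z enone F2. The conjugated C1=C10 bond is then isomerised (catalytic iodine or a thiol by reversible conjugate addition, or irradiation with recycling of the Z isomer) to the E enone F3. Reduction with (S)-2-methyl-CBS-oxazaborolidine and catecholborane then gives the 2R alcohol 20. This accepts the geometry the ring closure delivers, corrects it afterwards, and sets C2 by reagent control.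

**Step 5 (and with it step 6).**
- What may go wrong: loss of configuration. The C6 substituent is an electron-rich alkenyl group, so the allenylpalladium intermediate can equilibrate through a σ-propargyl/π-allyl form. In step 6 the iodonium ion can open to an allyl cation before the carboxylate closes.
- Fallback (sets out from acid 10 of eroded purity, returns at 11): classical resolution of the axially chiral acid. The acid is crystallised as its salt with 1-phenylethylamine, the ammonium allenoate F4 (the amine enantiomer is chosen by screening so that this salt separates), and the purified salt is submitted directly to iodine in MeCN, as documented for salts of 2,3-allenoic acids, to give 11.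

**Step 11.**
- What may go wrong: Lewis-acid opening or rearrangement of the epoxy ketone by the aluminium component, or competing methylenation of the lactone.
- Fallback (sets out from 17, returns at 19): the order is inverted and a Wittig reaction is used on a substrate whose acidic site is masked as its anion. NaNO2 with phloroglucinol in DMF converts 17 into the nitro epoxy ketone F5. One equivalent of NaN(SiMe3)2 at −78 °C turns it into the sodium nitronate F6, in which the butenolide is part of an extended anion and cannot be deprotonated at C6. Ph3P=CH2 then methylenates the ketone, and a buffered quench gives 19.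

**Step 14.**
- What may go wrong: over-reduction. Trivalent titanium may reduce the newly formed 4-oxobutenolide, an ene-dicarbonyl system, or the stabilised nitronate may be reduced too slowly.
- Fallback (sets out from 20, returns at 22): a two-stage route through the oxime. SnCl2 with PhSH and Et3N in MeCN reduces the secondary nitro group to the C8 oxime F7. Transoximation with glyoxylic acid in buffered aqueous THF then releases ketone 22.

**Step 17.**
- What may go wrong: poor or reversed facial selectivity, because the conformation of the ten-membered ring may override the catalyst.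
- Fallback (sets out from 24, returns at 26): the ring is allowed to decide. If substrate-controlled reduction with NaBH4 and CeCl3 in MeOH at −78 °C gives mainly the 8R alcohol F8, a Mitsunobu reaction with methacrylic acid, PPh3 and diisopropyl azodicarboxylate inverts C8 and installs the ester in one operation, giving 26 directly. SN2′ is blocked by the tetrasubstituted alkene.

## Further compounds

F1 | step 13 | (1(10)Z,2R,4E,6R,8RS)-13-[(tert-butyldimethylsilyl)oxy]-2-hydroxy-8-nitrogermacra-1(10),4,7(11)-trien-12,6-olide | O=[N+]([O-])C1C/C(C)=C\[C@H](O)C/C(C)=C/[C@H]2OC(=O)C(CO[Si](C)(C)C(C)(C)C)=C12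
F2 | step 13 | (1(10)Z,4E,6R,8RS)-13-[(tert-butyldimethylsilyl)oxy]-8-nitro-2-oxogermacra-1(10),4,7(11)-trien-12,6-olide | O=[N+]([O-])C1C/C(C)=C\C(=O)C/C(C)=C/[C@H]2OC(=O)C(CO[Si](C)(C)C(C)(C)C)=C12
F3 | step 13 | (1(10)E,4E,6R,8RS)-13-[(tert-butyldimethylsilyl)oxy]-8-nitro-2-oxogermacra-1(10),4,7(11)-trien-12,6-olide | O=[N+]([O-])C1C/C(C)=C/C(=O)C/C(C)=C/[C@H]2OC(=O)C(CO[Si](C)(C)C(C)(C)C)=C12
F4 | step 5 | 1-phenylethylammonium (Ra,5E)-2-{[(tert-butyldimethylsilyl)oxy]methyl}-6-methylnona-2,3,5,8-tetraenoate (amine stereochemistry not shown) | [O-]C(=O)C(CO[Si](C)(C)C(C)(C)C)=[C@]=C([H])/C=C(C)/CC=C.CC([NH3+])c1ccccc1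
F5 | step 11 | (5R)-5-{(1E)-3-[(2R,3S)-3-acetyloxiran-2-yl]-2-methylprop-1-en-1-yl}-3-{[(tert-butyldimethylsilyl)oxy]methyl}-4-(nitromethyl)furan-2(5H)-one | CC(=O)[C@H]1O[C@@H]1C/C(C)=C/[C@H]1OC(=O)C(CO[Si](C)(C)C(C)(C)C)=C1C[N+](=O)[O-]
F6 | step 11 | sodium nitronate of F5 | CC(=O)[C@H]1O[C@@H]1C/C(C)=C/[C@H]1OC(=O)C(CO[Si](C)(C)C(C)(C)C)=C1C=[N+]([O-])[O-].[Na+]
F7 | step 14 | (1(10)E,2R,4E,6R)-13-[(tert-butyldimethylsilyl)oxy]-2-hydroxy-8-(hydroxyimino)germacra-1(10),4,7(11)-trien-12,6-olide | ON=C1C/C(C)=C/[C@H](O)C/C(C)=C/[C@H]2OC(=O)C(CO[Si](C)(C)C(C)(C)C)=C12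
F8 | step 17 | (1(10)E,2R,4E,6R,8R)-2,13-diacetoxy-8-hydroxygermacra-1(10),4,7(11)-trien-12,6-olide | O[C@@H]1C/C(C)=C/[C@H](OC(C)=O)C/C(C)=C/[C@H]2OC(=O)C(COC(C)=O)=C12
A1 | alternative 1 | open-chain ynal, (2R,8S)-2,13-diacetoxy-8-[(tert-butyldimethylsilyl)oxy]-6,7-secogermacra-1(10)E,4E-dien-7(11)-yn-6-al | CC(=O)OCC#C[C@@H](O[Si](C)(C)C(C)(C)C)C/C(C)=C/[C@H](OC(C)=O)C/C(C)=C/C=O
A2 | alternative 1 | (1(10)E,2R,4E,6R,8S)-2,13-diacetoxy-8-[(tert-butyldimethylsilyl)oxy]germacra-1(10),4,7(11)-trien-12,6-olide | CC(C)(C)[Si](C)(C)O[C@H]1C/C(C)=C/[C@H](OC(C)=O)C/C(C)=C/[C@H]2OC(=O)C(COC(C)=O)=C12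
A3 | alternative 2 | (4S,6R,7S)-3-{[(tert-butyldimethylsilyl)oxy]methyl}-6-{(E)-2-[(tert-butyldimethylsilyl)oxy]ethenyl}-4-[(4-methoxybenzyl)oxy]-6-methyl-7-(prop-1-en-2-yl)-4,5,6,7-tetrahydro-1-benzofuran-7-ol | C=C(C)[C@@]1(O)c2occ(CO[Si](C)(C)C(C)(C)C)c2[C@@H](OCc2ccc(OC)cc2)C[C@]1(C)/C=C/O[Si](C)(C)C(C)(C)C
A4 | alternative 2 | ten-membered furanophane C5 enol triflate (2R,8S; C2 silyl ether, C8 4-methoxybenzyl ether, C13 silyl ether) | COc1ccc(CO[C@H]2C/C(C)=C/[C@H](O[Si](C)(C)C(C)(C)C)C/C(C)=C(\OS(=O)(=O)C(F)(F)F)c3occ(CO[Si](C)(C)C(C)(C)C)c23)cc1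
A5 | alternative 3 | open-chain C6 furylstannane with E C5 vinyl iodide (2R,8S; C2 acetate, C8 silyl ether, C13 acetate) | CCCC[Sn](CCCC)(CCCC)c1occ(COC(C)=O)c1[C@@H](O[Si](C)(C)C(C)(C)C)C/C(C)=C/[C@H](OC(C)=O)C/C(C)=C/I
A6 | alternative 3 | ten-membered 2,3-bridged furanophane (2R,8S; C2 acetate, C8 silyl ether, C13 acetate) | CC(C)(C)[Si](C)(C)O[C@H]1C/C(C)=C/[C@H](OC(C)=O)C/C(C)=C/c2occ(COC(C)=O)c12
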